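**Retrosynthetic overview**
1. Target ⇐ O‑acetylation and ester hydrolysis ⇐ (E)‑allylic alcohol from Zr‑catalysed methylalumination/formaldehyde trapping of a terminal alkyne.
2. C‑9 quaternary centre and 1(10)‑alkene ⇐ conjugate addition of a C4 alkyne unit to a bicyclic 9(10)‑en‑1‑one (anti to the 8‑methyl), enol triflate, reduction.
3. Enone ⇐ Diels–Alder adduct by C‑4 methylation, then sulfoxide elimination of a 9‑CH2SPh group (this carbon becomes C‑20) and enol‑ether hydrolysis.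
4. Ring A ⇐ Diels–Alder reaction of a ring‑B 2‑ethoxydiene with methyl acrylate (C2–C3 and C4–C5 bonds; C‑5 set by the ring‑B stereocentres).
5. Ring B ⇐ (S)‑pulegone (α′‑alkylation, retro‑aldol, enol triflate, Stille). Ring B comes from the pool; ring A is formed by the cycloaddition.

Assumption: (S)‑(−)‑pulegone (1) is bought as the source of C‑8; positions are given in halimane numbering (C‑1 to C‑20), with α the face of H‑5.

**Route**

Step 1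
Reactants: 1 (S)‑(−)‑pulegone
Product: 2 (2R,3S)‑3‑methyl‑2‑[(phenylsulfanyl)methyl]‑6‑(propan‑2‑ylidene)cyclohexan‑1‑one
Conditions: LiN(iPr)2, THF, −78 °C; PhSCH2Cl, NaI (cat.), HMPA, −78 → 0 °C
Reagents that add atoms: chloromethyl phenyl sulfide, ClCSc1ccccc1
Why: Kinetic α′‑deprotonation (the other α‑carbon is blocked by the isopropylidene) and enolate alkylation place CH2SPh on the future C‑9, trans to the adjacent methyl; this centre is epimerisable and is settled in step 2.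

Step 2
Reactants: 2 (2R,3S)‑3‑methyl‑2‑[(phenylsulfanyl)methyl]‑6‑(propan‑2‑ylidene)cyclohexan‑1‑one
Product: 3 (2R,3S)‑3‑methyl‑2‑[(phenylsulfanyl)methyl]cyclohexan‑1‑one
Conditions: 6 M HCl (aq), reflux, acetone distilled off
Reagents that add atoms: none
Why: Acid‑catalysed conjugate hydration and retro‑aldol cleavage remove acetone, and the α‑centre equilibrates to the trans (diequatorial) 2,3‑isomer while the pool centre (future C‑8) is untouched.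

Step 3
Reactants: 3 (2R,3S)‑3‑methyl‑2‑[(phenylsulfanyl)methyl]cyclohexan‑1‑one
Product: 4 (5S,6R)‑5‑methyl‑6‑[(phenylsulfanyl)methyl]cyclohex‑1‑en‑1‑yl trifluoromethanesulfonate
Conditions: LiN(iPr)2, THF, −78 °C; PhNTf2, −78 → 0 °C
Reagents that add atoms: N‑phenylbis(trifluoromethanesulfonimide), O=S(=O)(N(c1ccccc1)S(=O)(=O)C(F)(F)F)C(F)(F)F
Why: Kinetic enolisation at the unsubstituted α‑CH2 and O‑triflation give the less substituted enol triflate without touching the α‑stereocentre.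

Step 4
Reactants: 4 (5S,6R)‑5‑methyl‑6‑[(phenylsulfanyl)methyl]cyclohex‑1‑en‑1‑yl trifluoromethanesulfonate
Product: 5 ({[(1R,6S)‑2‑(1‑ethoxyethenyl)‑6‑methylcyclohex‑2‑en‑1‑yl]methyl}sulfanyl)benzene
Conditions: Bu3SnC(OEt)=CH2, Pd(PPh3)4 (5 mol %), LiCl, THF, 65 °C; Et3N‑buffered work‑up
Reagents that add atoms: tributyl(1‑ethoxyethenyl)stannane, CCCC[Sn](CCCC)(CCCC)C(=C)OCC
Why: Stille cross‑coupling of the enol triflate gives the electron‑rich 2‑ethoxy‑1,3‑diene with no stereocentre involved.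

Step 5
Reactants: 5 ({[(1R,6S)‑2‑(1‑ethoxyethenyl)‑6‑methylcyclohex‑2‑en‑1‑yl]methyl}sulfanyl)benzene; 6 methyl acrylate
Product: 7 methyl (1S,5R,6S,8aS)‑4‑ethoxy‑6‑methyl‑5‑[(phenylsulfanyl)methyl]‑1,2,3,5,6,7,8,8a‑octahydronaphthalene‑1‑carboxylate (endo adduct; its C‑1 epimer is carried along)
Conditions: 6 (5 equiv), toluene, BHT (cat.), sealed tube, 110 °C, 48 h
Reagents that add atoms: none
Why: Thermal Diels–Alder reaction forms ring A with "para" regiochemistry to the 2‑ethoxy group (ester carbon on C‑5); the dienophile adds anti to the allylic C‑9 CH2SPh group, which A(1,3) strain with the ethoxy group keeps pseudoaxial, so the C4–C5 bond is cis to the 8‑methyl and H‑5 is α, while the endo/exo centre at C‑4 is erased in step 6.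

Step 6
Reactants: 7 methyl (1S,5R,6S,8aS)‑4‑ethoxy‑6‑methyl‑5‑[(phenylsulfanyl)methyl]‑1,2,3,5,6,7,8,8a‑octahydronaphthalene‑1‑carboxylate
Product: 8 methyl (1S,5R,6S,8aR)‑4‑ethoxy‑1,6‑dimethyl‑5‑[(phenylsulfanyl)methyl]‑1,2,3,5,6,7,8,8a‑octahydronaphthalene‑1‑carboxylate
Conditions: LiN(iPr)2, THF, −78 °C; MeI, DMPU, −78 → −20 °C
Reagents that add atoms: iodomethane, CI
Why: Ester enolate alkylation sets the C‑4 quaternary centre: MeI enters from the equatorial (α) direction, trans to the C5–C6 bond, leaving the ester axial (β), the usual outcome for C‑4 ester enolates in such decalins.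

Step 7
Reactants: 8 methyl (1S,5R,6S,8aR)‑4‑ethoxy‑1,6‑dimethyl‑5‑[(phenylsulfanyl)methyl]‑1,2,3,5,6,7,8,8a‑octahydronaphthalene‑1‑carboxylate
Product: 9 methyl (1S,5R,6S,8aR)‑5‑[(benzenesulfinyl)methyl]‑4‑ethoxy‑1,6‑dimethyl‑1,2,3,5,6,7,8,8a‑octahydronaphthalene‑1‑carboxylate (both sulfur epimers)
Conditions: NaIO4, NaHCO3, MeOH/H2O, 0 °C → rt
Reagents that add atoms: sodium periodate, [Na+].[O-]I(=O)(=O)=O
Why: Periodate oxidises the sulfide to the sulfoxide without over‑oxidation and without attacking the enol ether under buffered conditions.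

Step 8
Reactants: 9 methyl (1S,5R,6S,8aR)‑5‑[(benzenesulfinyl)methyl]‑4‑ethoxy‑1,6‑dimethyl‑1,2,3,5,6,7,8,8a‑octahydronaphthalene‑1‑carboxylate
Product: 11 methyl (1S,6S,8aR)‑1,5,6‑trimethyl‑4‑oxo‑1,2,3,4,6,7,8,8a‑octahydronaphthalene‑1‑carboxylate, via dienol ether 10 (not isolated)
Conditions: toluene, NaHCO3 (solid), 110 °C; then 1 M HCl, THF, 0 °C
Reagents that add atoms: water, O
Why: Thermal syn (Ei) sulfoxide elimination can only take H‑9, so the exocyclic methylene forms regiospecifically, and acid hydrolysis of the resulting 2‑ethoxydiene by γ‑protonation gives the 9(10)‑en‑1‑one with the former CH2S carbon as the C‑20 methyl and H‑5 never involved.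

Step 9
Reactants: 11 methyl (1S,6S,8aR)‑1,5,6‑trimethyl‑4‑oxo‑1,2,3,4,6,7,8,8a‑octahydronaphthalene‑1‑carboxylate; 12 (4‑bromobut‑1‑yn‑1‑yl)trimethylsilane
Product: 15 methyl (1S,5R,6S,8aR)‑1,5,6‑trimethyl‑4‑[(trifluoromethanesulfonyl)oxy]‑5‑[4‑(trimethylsilyl)but‑3‑yn‑1‑yl]‑1,2,3,5,6,7,8,8a‑octahydronaphthalene‑1‑carboxylate, via Grignard reagent 13 (not isolated), via magnesium enolate 14 (not isolated)
Conditions: 12, Mg, THF, 40 °C; CuBr·SMe2 (0.5 equiv), THF/Me2S, −78 → −20 °C, add 11; then PhNTf2, −78 °C → rt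
Reagents that add atoms: N‑phenylbis(trifluoromethanesulfonimide), O=S(=O)(N(c1ccccc1)S(=O)(=O)C(F)(F)F)C(F)(F)F
Why: Copper‑mediated conjugate addition creates the C‑9 quaternary centre by axial attack anti to the pseudoaxial 8‑methyl (chain α, 9‑methyl β), and the regiodefined enolate is O‑triflated in the same flask.

Step 10
Reactants: 15 methyl (1S,5R,6S,8aR)‑1,5,6‑trimethyl‑4‑[(trifluoromethanesulfonyl)oxy]‑5‑[4‑(trimethylsilyl)but‑3‑yn‑1‑yl]‑1,2,3,5,6,7,8,8a‑octahydronaphthalene‑1‑carboxylate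
Product: 17 methyl (1S,5R,6S,8aR)‑5‑(but‑3‑yn‑1‑yl)‑1,5,6‑trimethyl‑1,2,3,5,6,7,8,8a‑octahydronaphthalene‑1‑carboxylate, via silylalkyne ester 16 (not isolated)
Conditions: Pd(OAc)2 (5 mol %), PPh3, Bu3N, HCO2H, DMF, 60 °C; then K2CO3, MeOH, rt
Reagents that add atoms: none
Why: Palladium‑catalysed formate reduction of the enol triflate gives the 1(10)‑alkene exactly where the enolate was, and methanolysis then removes the alkynyl silyl group; no stereocentre is touched.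

Step 11
Reactants: 17 methyl (1S,5R,6S,8aR)‑5‑(but‑3‑yn‑1‑yl)‑1,5,6‑trimethyl‑1,2,3,5,6,7,8,8a‑octahydronaphthalene‑1‑carboxylate
Product: 18 methyl (1S,5R,6S,8aR)‑5‑[(3E)‑5‑hydroxy‑3‑methylpent‑3‑en‑1‑yl]‑1,5,6‑trimethyl‑1,2,3,5,6,7,8,8a‑octahydronaphthalene‑1‑carboxylate
Conditions: AlMe3, Cp2ZrCl2 (0.25 equiv), CH2Cl2, 0 °C → rt; then n‑BuLi, THF, −78 °C; (CH2O)n, −78 °C → rt
Reagents that add atoms: trimethylaluminium, C[Al](C)C; formaldehyde (from paraformaldehyde), C=O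
Why: Negishi zirconium‑catalysed carboalumination adds Me and Al syn across the terminal alkyne (Me on the internal carbon), and the alanate reacts with formaldehyde with retention, giving only the (E)‑trisubstituted allylic alcohol.

Step 12
Reactants: 18 methyl (1S,5R,6S,8aR)‑5‑[(3E)‑5‑hydroxy‑3‑methylpent‑3‑en‑1‑yl]‑1,5,6‑trimethyl‑1,2,3,5,6,7,8,8a‑octahydronaphthalene‑1‑carboxylate
Product: 19 (1S,5R,6S,8aR)‑5‑[(3E)‑5‑hydroxy‑3‑methylpent‑3‑en‑1‑yl]‑1,5,6‑trimethyl‑1,2,3,5,6,7,8,8a‑octahydronaphthalene‑1‑carboxylic acid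
Conditions: KOH, MeOH/H2O, 80 °C; then 1 M HCl
Reagents that add atoms: potassium hydroxide, [K+].[OH-]
Why: Saponification of the hindered axial methyl ester is done before the base‑labile acetate is installed; the quaternary C‑4 cannot epimerise.

Step 13
Reactants: 19 (1S,5R,6S,8aR)‑5‑[(3E)‑5‑hydroxy‑3‑methylpent‑3‑en‑1‑yl]‑1,5,6‑trimethyl‑1,2,3,5,6,7,8,8a‑octahydronaphthalene‑1‑carboxylic acid
Product: 20 (1S,5R,6S,8aR)‑5‑[(3E)‑5‑(acetyloxy)‑3‑methylpent‑3‑en‑1‑yl]‑1,5,6‑trimethyl‑1,2,3,5,6,7,8,8a‑octahydronaphthalene‑1‑carboxylic acid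
Conditions: Ac2O, pyridine, DMAP (cat.), CH2Cl2, 0 °C; aqueous work‑up
Reagents that add atoms: acetic anhydride, CC(=O)OC(C)=O
Why: The primary allylic alcohol is acetylated selectively; any mixed anhydride of the hindered tertiary acid is hydrolysed back on aqueous work‑up.

**Compound list**
1 | (S)‑(−)‑pulegone, (5S)‑5‑methyl‑2‑(propan‑2‑ylidene)cyclohexan‑1‑one | C[C@H]1CCC(=C(C)C)C(=O)C1 | starting material
2 | (2R,3S)‑3‑methyl‑2‑[(phenylsulfanyl)methyl]‑6‑(propan‑2‑ylidene)cyclohexan‑1‑one | C[C@H]1CCC(=C(C)C)C(=O)[C@@H]1CSc2ccccc2 | intermediate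
3 | (2R,3S)‑3‑methyl‑2‑[(phenylsulfanyl)methyl]cyclohexan‑1‑one | C[C@H]1CCCC(=O)[C@@H]1CSc2ccccc2 | intermediate
4 | (5S,6R)‑5‑methyl‑6‑[(phenylsulfanyl)methyl]cyclohex‑1‑en‑1‑yl trifluoromethanesulfonate | C[C@H]1CCC=C(OS(=O)(=O)C(F)(F)F)[C@@H]1CSc2ccccc2 | intermediate
5 | ({[(1R,6S)‑2‑(1‑ethoxyethenyl)‑6‑methylcyclohex‑2‑en‑1‑yl]methyl}sulfanyl)benzene | C[C@H]1CCC=C(C(=C)OCC)[C@@H]1CSc2ccccc2 | intermediate
6 | methyl acrylate | C=CC(=O)OC | starting material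
7 | methyl (1S,5R,6S,8aS)‑4‑ethoxy‑6‑methyl‑5‑[(phenylsulfanyl)methyl]‑1,2,3,5,6,7,8,8a‑octahydronaphthalene‑1‑carboxylate | C(Sc3ccccc3)[C@H]1C2=C(OCC)CC[C@H](C(=O)OC)[C@@H]2CC[C@@H]1C | intermediate
8 | methyl (1S,5R,6S,8aR)‑4‑ethoxy‑1,6‑dimethyl‑5‑[(phenylsulfanyl)methyl]‑1,2,3,5,6,7,8,8a‑octahydronaphthalene‑1‑carboxylate | C(Sc3ccccc3)[C@H]1C2=C(OCC)CC[C@](C)(C(=O)OC)[C@@H]2CC[C@@H]1C | intermediate
9 | methyl (1S,5R,6S,8aR)‑5‑[(benzenesulfinyl)methyl]‑4‑ethoxy‑1,6‑dimethyl‑1,2,3,5,6,7,8,8a‑octahydronaphthalene‑1‑carboxylate | O=S(C[C@H]1C2=C(OCC)CC[C@](C)(C(=O)OC)[C@@H]2CC[C@@H]1C)c3ccccc3 | intermediate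
10 | methyl (1S,6S,8aR)‑4‑ethoxy‑1,6‑dimethyl‑5‑methylidene‑1,2,3,5,6,7,8,8a‑octahydronaphthalene‑1‑carboxylate | C=C1C2=C(OCC)CC[C@](C)(C(=O)OC)[C@@H]2CC[C@@H]1C | intermediate
11 | methyl (1S,6S,8aR)‑1,5,6‑trimethyl‑4‑oxo‑1,2,3,4,6,7,8,8a‑octahydronaphthalene‑1‑carboxylate | CC1=C2C(=O)CC[C@](C)(C(=O)OC)[C@@H]2CC[C@@H]1C | intermediate
12 | (4‑bromobut‑1‑yn‑1‑yl)trimethylsilane | C[Si](C)(C)C#CCCBr | starting material
13 | [4‑(trimethylsilyl)but‑3‑yn‑1‑yl]magnesium bromide | C[Si](C)(C)C#CCC[Mg]Br | intermediate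
14 | methyl (1S,5R,6S,8aR)‑4‑[(bromomagnesio)oxy]‑1,5,6‑trimethyl‑5‑[4‑(trimethylsilyl)but‑3‑yn‑1‑yl]‑1,2,3,5,6,7,8,8a‑octahydronaphthalene‑1‑carboxylate | C[Si](C)(C)C#CCC[C@@]1(C)C2=C(O[Mg]Br)CC[C@](C)(C(=O)OC)[C@@H]2CC[C@@H]1C | intermediate
15 | methyl (1S,5R,6S,8aR)‑1,5,6‑trimethyl‑4‑[(trifluoromethanesulfonyl)oxy]‑5‑[4‑(trimethylsilyl)but‑3‑yn‑1‑yl]‑1,2,3,5,6,7,8,8a‑octahydronaphthalene‑1‑carboxylate | C[Si](C)(C)C#CCC[C@@]1(C)C2=C(OS(=O)(=O)C(F)(F)F)CC[C@](C)(C(=O)OC)[C@@H]2CC[C@@H]1C | intermediate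
16 | methyl (1S,5R,6S,8aR)‑1,5,6‑trimethyl‑5‑[4‑(trimethylsilyl)but‑3‑yn‑1‑yl]‑1,2,3,5,6,7,8,8a‑octahydronaphthalene‑1‑carboxylate | C[Si](C)(C)C#CCC[C@@]1(C)C2=CCC[C@](C)(C(=O)OC)[C@@H]2CC[C@@H]1C | intermediate
17 | methyl (1S,5R,6S,8aR)‑5‑(but‑3‑yn‑1‑yl)‑1,5,6‑trimethyl‑1,2,3,5,6,7,8,8a‑octahydronaphthalene‑1‑carboxylate | C#CCC[C@@]1(C)C2=CCC[C@](C)(C(=O)OC)[C@@H]2CC[C@@H]1C | intermediate
18 | methyl (1S,5R,6S,8aR)‑5‑[(3E)‑5‑hydroxy‑3‑methylpent‑3‑en‑1‑yl]‑1,5,6‑trimethyl‑1,2,3,5,6,7,8,8a‑octahydronaphthalene‑1‑carboxylate | OC/C=C(\C)CC[C@@]1(C)C2=CCC[C@](C)(C(=O)OC)[C@@H]2CC[C@@H]1C | intermediate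
19 | (1S,5R,6S,8aR)‑5‑[(3E)‑5‑hydroxy‑3‑methylpent‑3‑en‑1‑yl]‑1,5,6‑trimethyl‑1,2,3,5,6,7,8,8a‑octahydronaphthalene‑1‑carboxylic acid | OC/C=C(\C)CC[C@@]1(C)C2=CCC[C@](C)(C(=O)O)[C@@H]2CC[C@@H]1C | intermediate
20 | (1S,5R,6S,8aR)‑5‑[(3E)‑5‑(acetyloxy)‑3‑methylpent‑3‑en‑1‑yl]‑1,5,6‑trimethyl‑1,2,3,5,6,7,8,8a‑octahydronaphthalene‑1‑carboxylic acid (CNP0276297.2) | CC(=O)OC/C=C(\C)CC[C@@]1(C)C2=CCC[C@](C)(C(=O)O)[C@@H]2CC[C@@H]1C | target

**Step count and weak points**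
Total: 13 steps. Longest linear sequence: 13 steps (1 → 20); 6 and 12 are bought and enter at steps 5 and 9.

Step 5 (Diels–Alder) is the least certain: the 2‑ethoxydiene is hindered and acid‑sensitive, and the facial ratio at C‑5 rests on conformational argument, not direct precedent. The fallback sets out from 5 and returns at 7. Mild hydrolysis (oxalic acid, wet THF) gives the acetyl enone 1‑{(5S,6R)‑5‑methyl‑6‑[(phenylsulfanyl)methyl]cyclohex‑1‑en‑1‑yl}ethan‑1‑one F2. Its kinetic lithium enolate (LiN(iPr)2, THF, −78 °C) is annulated with 6 by two consecutive Michael additions at −78 °C, a stepwise anionic route with the same bond set, to give the ring‑A lithium enolate methyl (1S,5R,6S,8aS)‑4‑(lithiooxy)‑6‑methyl‑5‑[(phenylsulfanyl)methyl]‑1,2,3,5,6,7,8,8a‑octahydronaphthalene‑1‑carboxylate F3. O‑Ethylation with Et3O·BF4 in HMPA then gives 7.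

Step 9 (conjugate addition) must build a quaternary centre on a tetrasubstituted enone and may stall or give 1,2‑addition. The fallback sets out from 11 and returns at 16. 1,2‑Reduction (NaBH4, CeCl3·7H2O, MeOH, −78 °C) gives the allylic alcohol methyl (1S,4R,6S,8aR)‑4‑hydroxy‑1,5,6‑trimethyl‑1,2,3,4,6,7,8,8a‑octahydronaphthalene‑1‑carboxylate F4. Esterification (picolinic acid, DCC, DMAP) gives the picolinate methyl (1S,4R,6S,8aR)‑1,5,6‑trimethyl‑4‑[(pyridine‑2‑carbonyl)oxy]‑1,2,3,4,6,7,8,8a‑octahydronaphthalene‑1‑carboxylate F5. Anti‑selective SN2′ displacement by Grignard reagent 13 with CuBr·SMe2 forms the C‑9 centre and the 1(10)‑alkene together and gives 16. If the reduction gives the other C‑4 alcohol epimer, its N‑phenylcarbamate is used for a syn‑selective displacement instead.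

Step 1 (enolate alkylation with an α‑chloro sulfide) can be slow or give O‑ and di‑alkylation. The fallback sets out from 1 and returns at 2. The cross‑conjugated silyl dienol ether trimethyl{[(3S)‑3‑methyl‑6‑(propan‑2‑ylidene)cyclohex‑1‑en‑1‑yl]oxy}silane F1 is made (LiN(iPr)2, TMSCl, THF, −78 °C). It is then alkylated with PhSCH2Cl and catalytic ZnBr2 (CH2Cl2, rt), a Lewis‑acid SN1 attack of the thionium ion on the silyl enol ether, which gives 2.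

Further compounds
F1 | step 1 | trimethyl{[(3S)‑3‑methyl‑6‑(propan‑2‑ylidene)cyclohex‑1‑en‑1‑yl]oxy}silane | C[C@H]1CCC(=C(C)C)C(O[Si](C)(C)C)=C1
F2 | step 5 | 1‑{(5S,6R)‑5‑methyl‑6‑[(phenylsulfanyl)methyl]cyclohex‑1‑en‑1‑yl}ethan‑1‑one | C[C@H]1CCC=C(C(C)=O)[C@@H]1CSc2ccccc2
F3 | step 5 | methyl (1S,5R,6S,8aS)‑4‑(lithiooxy)‑6‑methyl‑5‑[(phenylsulfanyl)methyl]‑1,2,3,5,6,7,8,8a‑octahydronaphthalene‑1‑carboxylate | C(Sc3ccccc3)[C@H]1C2=C(O[Li])CC[C@H](C(=O)OC)[C@@H]2CC[C@@H]1C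
F4 | step 9 | methyl (1S,4R,6S,8aR)‑4‑hydroxy‑1,5,6‑trimethyl‑1,2,3,4,6,7,8,8a‑octahydronaphthalene‑1‑carboxylate | CC1=C2[C@H](O)CC[C@](C)(C(=O)OC)[C@@H]2CC[C@@H]1C
F5 | step 9 | methyl (1S,4R,6S,8aR)‑1,5,6‑trimethyl‑4‑[(pyridine‑2‑carbonyl)oxy]‑1,2,3,4,6,7,8,8a‑octahydronaphthalene‑1‑carboxylate | CC1=C2[C@H](OC(=O)c3ccccn3)CC[C@](C)(C(=O)OC)[C@@H]2CC[C@@H]1C
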